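**Retrosynthetic overview**
1. Ring B and the spiro centre are made last, by an intramolecular vinylogous aldol addition of the δ-lactone γ-carbon to a methyl ketone held on the cage.
2. The cage comes from an intramolecular Diels–Alder reaction of a 6,6-disubstituted cyclohexa-2,4-dienone with a tethered 1,1-disubstituted alkene (bicyclo[2.2.2]octenone and cyclopentane together); the butenolide closes by lactonisation.
3. Key disconnection: the quaternary C–CH2 bond of that dienone. A tethered alkene attacks the ortho carbon of the oxidised (phenoxenium-type) phenol; a 1,2-hydride shift then turns the carbinol-ether tether into the methyl ketone and cuts the tether.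
4. The tethered phenol comes from reductive etherification of a formyl benzoate with an (R)-propargylic alcohol, then ethylene enyne metathesis. The alcohol comes from a hexynoate/acetone aldol, Z-olefination/lactonisation and acetaldehyde alkynylation.
5. Ring order: δ-lactone (ring A) → quaternary centre, bicyclo[2.2.2]octene, cyclopentane and butenolide (one flask) → cyclohexane ring B.

Assumption: the target is andibenin B exactly as drawn in the SMILES. Centres that are planarised or equilibrated in step 8 (lactone C5, the acetyl-bearing carbon) are carried as epimer mixtures and left undefined in the SMILES of those intermediates.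

Step 1
Reactants: 1 methyl 4-hydroxy-3,5-dimethylbenzoate; 2 dichloromethyl methyl ether
Product: 3 methyl 2-formyl-4-hydroxy-3,5-dimethylbenzoate
Conditions: 2, TiCl4, CH2Cl2, 0 → 23 °C; then H2O
Reagents that add atoms: water, O
Why: Rieche formylation (Friedel–Crafts type); the two free ring positions are equivalent and each is activated by an ortho and a para methyl group, so one aldehyde forms and no stereocentre is involved.

Step 2
Reactants: 4 methyl hex-5-ynoate; 5 acetone
Product: 6 methyl 2-(2-hydroxypropan-2-yl)hex-5-ynoate (racemic)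
Conditions: LiN(iPr)2 (2.1 equiv), THF, −78 °C; then 5 (1.0 equiv); AcOH
Reagents that add atoms: none
Why: Aldol addition of the ester enolate to acetone; the alkynyl lithium formed by the second equivalent of base is far slower toward a ketone at −78 °C, and the new centre is left racemic because it is planarised in step 8.

Step 3
Reactants: 6 methyl 2-(2-hydroxypropan-2-yl)hex-5-ynoate; 7 methyl 2-[bis(2,2,2-trifluoroethoxy)phosphoryl]acetate
Product: 10 5-(but-3-yn-1-yl)-6,6-dimethyl-5,6-dihydro-2H-pyran-2-one (racemic), via hydroxy aldehyde 8 (not isolated), via Z-hydroxy enoate 9 (not isolated)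
Conditions: iBu2AlH (2.2 equiv), CH2Cl2, −78 °C; then 7, KN(SiMe3)2, 18-crown-6, THF, −78 → 23 °C; aq. KNaC4H4O6
Reagents that add atoms: none
Why: One-pot ester-to-aldehyde reduction and Still–Gennari (Z-selective Horner–Wadsworth–Emmons) olefination; the Z geometry puts the ester next to the tertiary alkoxide, which lactonises at once.

Step 4
Reactants: 10 5-(but-3-yn-1-yl)-6,6-dimethyl-5,6-dihydro-2H-pyran-2-one; 11 acetaldehyde
Product: 12 5-[(5R)-5-hydroxyhex-3-yn-1-yl]-6,6-dimethyl-5,6-dihydro-2H-pyran-2-one (both epimers at lactone C5)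
Conditions: Me2Zn, (S,S)-ProPhenol (10 mol %), Ph3PO (20 mol %), 11 (slow addition), PhMe, 4 °C; aq. HCl
Reagents that add atoms: none
Why: Catalytic enantioselective alkynylzinc addition to an aldehyde; the ligand antipode is chosen to give the R carbinol (the sense is confirmed by Mosher ester analysis), and Me2Zn leaves the lactone alone.

Step 5
Reactants: 12 5-[(5R)-5-hydroxyhex-3-yn-1-yl]-6,6-dimethyl-5,6-dihydro-2H-pyran-2-one; 3 methyl 2-formyl-4-hydroxy-3,5-dimethylbenzoate
Product: 13 methyl 2-({[(2R)-6-(6,6-dimethyl-2-oxo-5,6-dihydro-2H-pyran-5-yl)hex-3-yn-2-yl]oxy}methyl)-4-hydroxy-3,5-dimethylbenzoate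
Conditions: 3 (1.3 equiv), Et3SiH, BiBr3 (5 mol %), MeCN, 0 → 23 °C
Reagents that add atoms: none
Why: Reductive etherification (mixed acetal/oxocarbenium formation, then hydride transfer from the silane); the carbinol C–O bond is never broken, so R is retained.

Step 6
Reactants: 13 the propargylic benzyl ether of step 5; 14 ethylene
Product: 15 methyl 2-({[(2R)-6-(6,6-dimethyl-2-oxo-5,6-dihydro-2H-pyran-5-yl)-3,4-dimethylidenehexan-2-yl]oxy}methyl)-4-hydroxy-3,5-dimethylbenzoate
Conditions: 14 (1 atm), second-generation Grubbs catalyst (10 mol %), PhMe, 80 °C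
Reagents that add atoms: none
Why: Ethylene–alkyne cross (enyne) metathesis turns the internal alkyne into the 2,3-disubstituted 1,3-diene; the conjugated cis alkene of the lactone is inert and no stereocentre is touched.

Step 7
Reactants: 15 the phenolic diene ether of step 6
Product: 19 seco-andibenin B methyl ketone (the target lacking the bond between the spiro carbon and the carbinol carbon; epimers at lactone C5 and at the acetyl-bearing carbon), via cyclic oxocarbenium ion 16 (not isolated), via dienone hydroxy ester 17 (not isolated), via dienone butenolide 18 (not isolated)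
Conditions: PhI(OAc)2 (1.1 equiv), (CF3)2CHOH/CH2Cl2, −20 °C; then H2O, 23 °C; then PhMe, 80 °C
Reagents that add atoms: water, O
Why: Proposed new method: ligand exchange of the phenol with PhI(OAc)2 gives an aryloxy-iodane that reacts as a phenoxenium (enolonium-type) ion, so the methyl-bearing ortho carbon C3 of the benzoate, normally a nucleophile, is attacked by the terminal carbon of the tethered 1,1-disubstituted alkene, also a nucleophile, through a seven-membered transition state (the tether on the neighbouring benzylic oxygen reaches only this ortho carbon, and the para carbon is blocked and deactivated by the ester); the tertiary allyl cation is quenched by a 1,2-hydride shift from the carbinol carbon (semipinacol, oxidative Prins–pinacol type) to give 16, hydrolysis releases the methyl ketone and the primary alcohol of 17, which lactonises to 18, and the cyclohexa-2,4-dienone then undergoes the intramolecular Diels–Alder reaction on the face carrying the side chain, which fixes the other four cage stereocentres from the new quaternary centre, whose R configuration is relayed from the R carbinol (methyl pseudo-equatorial and C–H eclipsing the diene substituent in the seven-membered transition state); the closest known reaction types are hypervalent-iodine oxidative dearomatisation of phenols with alkene capture and pinacol-type shift, and Diels–Alder reactions of 6,6-disubstituted cyclohexa-2,4-dienones.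

Step 8
Reactants: 19 seco-andibenin B methyl ketone
Product: 20 andibenin B
Conditions: LiN(SiMe3)2 (1.1 equiv), THF, −78 → 0 °C; AcOH
Reagents that add atoms: none
Why: Intramolecular vinylogous aldol addition: reversible proton transfer funnels the material through the Li dienolate of the 5,6-dihydropyran-2-one, whose γ-carbon is the only nucleophilic site that reaches the ketone through a six-membered ring; a Li-bridged transition state keeps the ketone oxygen on the enolate-oxygen side (anti to the C(CH3)2–O bond) and the ketone methyl equatorial, away from the cage, which is expected to give the target configuration at the spiro and carbinol carbons, while the acetyl-bearing carbon equilibrates to the exo epimer, the only one that can close.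

**Compound list**
1 | methyl 4-hydroxy-3,5-dimethylbenzoate | COC(=O)c1cc(C)c(O)c(C)c1 | starting material
2 | dichloromethyl methyl ether | COC(Cl)Cl | starting material
3 | methyl 2-formyl-4-hydroxy-3,5-dimethylbenzoate | COC(=O)c1cc(C)c(O)c(C)c1C=O | intermediate
4 | methyl hex-5-ynoate | COC(=O)CCCC#C | starting material
5 | acetone | CC(C)=O | starting material
6 | methyl 2-(2-hydroxypropan-2-yl)hex-5-ynoate (racemic) | COC(=O)C(CCC#C)C(C)(C)O | intermediate
7 | methyl 2-[bis(2,2,2-trifluoroethoxy)phosphoryl]acetate | COC(=O)CP(=O)(OCC(F)(F)F)OCC(F)(F)F | starting material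
8 | 2-(2-hydroxypropan-2-yl)hex-5-ynal (racemic, not isolated) | O=CC(CCC#C)C(C)(C)O | intermediate
9 | methyl (2Z)-4-(2-hydroxypropan-2-yl)oct-2-en-7-ynoate (racemic, not isolated) | COC(=O)/C=C\C(CCC#C)C(C)(C)O | intermediate
10 | 5-(but-3-yn-1-yl)-6,6-dimethyl-5,6-dihydro-2H-pyran-2-one (racemic) | C#CCCC1C=CC(=O)OC1(C)C | intermediate
11 | acetaldehyde | CC=O | starting material
12 | 5-[(5R)-5-hydroxyhex-3-yn-1-yl]-6,6-dimethyl-5,6-dihydro-2H-pyran-2-one (both C5 epimers) | C[C@@H](O)C#CCCC1C=CC(=O)OC1(C)C | intermediate
13 | methyl 2-({[(2R)-6-(6,6-dimethyl-2-oxo-5,6-dihydro-2H-pyran-5-yl)hex-3-yn-2-yl]oxy}methyl)-4-hydroxy-3,5-dimethylbenzoate | COC(=O)c1cc(C)c(O)c(C)c1CO[C@H](C)C#CCCC1C=CC(=O)OC1(C)C | intermediate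
14 | ethylene | C=C | starting material
15 | methyl 2-({[(2R)-6-(6,6-dimethyl-2-oxo-5,6-dihydro-2H-pyran-5-yl)-3,4-dimethylidenehexan-2-yl]oxy}methyl)-4-hydroxy-3,5-dimethylbenzoate | COC(=O)c1cc(C)c(O)c(C)c1CO[C@H](C)C(=C)C(=C)CCC1C=CC(=O)OC1(C)C | intermediate
16 | acetate of the cyclic oxocarbenium ion: cyclohexa-2,4-dienone (R at the new quaternary carbon) fused to the seven-membered ring C–CH2–CH(dienyl)–C(CH3)=O(+)–CH2 (not isolated) | COC(=O)C1=C2C[O+]=C(C)C(C[C@@]2(C)C(=O)C(C)=C1)C(=C)CCC3C=CC(=O)OC3(C)C.CC(=O)[O-] | intermediate
17 | methyl (3R)-3-[2-acetyl-5-(6,6-dimethyl-2-oxo-5,6-dihydro-2H-pyran-5-yl)-3-methylidenepentyl]-2-(hydroxymethyl)-3,5-dimethyl-4-oxocyclohexa-1,5-diene-1-carboxylate (not isolated) | COC(=O)C1=C(CO)[C@@](C)(CC(C(C)=O)C(=C)CCC2C=CC(=O)OC2(C)C)C(=O)C(C)=C1 | intermediate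
18 | (4R)-4-[2-acetyl-5-(6,6-dimethyl-2-oxo-5,6-dihydro-2H-pyran-5-yl)-3-methylidenepentyl]-4,6-dimethyl-2-benzofuran-1,5(3H,4H)-dione (not isolated) | CC1=CC2=C(COC2=O)[C@@](C)(CC(C(C)=O)C(=C)CCC3C=CC(=O)OC3(C)C)C1=O | intermediate
19 | seco-andibenin B methyl ketone: bicyclo[2.2.2]octenone/cyclopentane/butenolide cage with the five cage centres as in 20, an acetyl group on the cyclopentane CH and a 2-(lactonyl)ethyl chain on the adjacent quaternary carbon (epimers at the acetyl-bearing carbon and lactone C5) | CC1(C)OC(=O)C=CC1CC[C@@]12C[C@@]3(C)C=C4C(=O)OC[C@]41[C@@](C)(CC2C(C)=O)C3=O | intermediate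
20 | andibenin B | CC1(C)OC(=O)C=C[C@]12CC[C@@]13C[C@@]4(C)C=C5C(=O)OC[C@]51[C@@](C)(C[C@H]3[C@@]2(C)O)C4=O | target

**Total step count:** 8. **Longest linear sequence:** 7 (steps 2–8).

**The three steps most likely to fail**

Step 7. The iodane may be captured at the ester-bearing para carbon or lose a benzylic proton to a quinone methide instead of closing the seven-membered ring, and the relay of chirality from the carbinol may be weak or opposite in sense. The fallback sets out from 12 and 3 and comes back at 19; it replaces the oxidative closure by a base-mediated dearomative Michael addition followed by the same Diels–Alder reaction. Oxidation of 12 with MnO2 gives the ynone 6,6-dimethyl-5-(5-oxohex-3-yn-1-yl)-5,6-dihydro-2H-pyran-2-one F1. Ethylene and the second-generation Grubbs catalyst convert it into the 2-acetyl-1,3-diene 5-(3,4-dimethylidene-5-oxohexyl)-6,6-dimethyl-5,6-dihydro-2H-pyran-2-one F2, used at once. Separately NaBH4 reduces 3 to methyl 4-hydroxy-2-(hydroxymethyl)-3,5-dimethylbenzoate F3, which lactonises under TsOH to 5-hydroxy-4,6-dimethyl-2-benzofuran-1(3H)-one F4. F4 and F2 with Cs2CO3 in PhMe at 60 °C (or a cinchona-derived ammonium phenoxide for enantiocontrol) combine by reversible C-alkylation at C4 of the phenoxide to give dienone 18, which the intramolecular Diels–Alder reaction drains to 19.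

Step 8. The base enolises the methyl ketone first, the ketone enolate may add in Michael fashion to the unsaturated lactone, and the facial selectivity at the spiro carbon is not secured by precedent. The fallback goes from 19 to 20 and generates the nucleophile reductively instead of by deprotonation. Radical bromination (NBS, hν) at the tertiary allylic γ-carbon of the lactone gives the γ-bromo lactone 5-bromo seco-andibenin B methyl ketone F5. CrCl2 in THF then forms the chromium dienolate without base, and this closes ring B through its γ-carbon in a Reformatsky-type addition to give 20.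

Step 5. The hindered aldehyde may simply be reduced to the benzylic alcohol, which lactonises to the phthalide and is lost. The fallback sets out from 3 and 12 and comes back at 19; it uses an acyl-acetal tether instead of the ether. Acid-catalysed exchange (TsOH, PhMe) of 3 with 12 gives the 3-alkoxyphthalide 3-{[(2R)-6-(6,6-dimethyl-2-oxo-5,6-dihydro-2H-pyran-5-yl)hex-3-yn-2-yl]oxy}-5-hydroxy-4,6-dimethyl-2-benzofuran-1(3H)-one F6. Enyne metathesis with ethylene gives the corresponding 3,4-dimethylidene diene F7. The PhI(OAc)2 cascade of step 7 then ends, after hydrolysis and Diels–Alder reaction, at the cage lactol (19 with OH on the butenolide CH2 carbon) F8, which Et3SiH/CF3CO2H reduces to 19.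

**Further compounds**
F1 | step 7 | 6,6-dimethyl-5-(5-oxohex-3-yn-1-yl)-5,6-dihydro-2H-pyran-2-one | CC(=O)C#CCCC1C=CC(=O)OC1(C)C
F2 | step 7 | 5-(3,4-dimethylidene-5-oxohexyl)-6,6-dimethyl-5,6-dihydro-2H-pyran-2-one | CC(=O)C(=C)C(=C)CCC1C=CC(=O)OC1(C)C
F3 | step 7 | methyl 4-hydroxy-2-(hydroxymethyl)-3,5-dimethylbenzoate | COC(=O)c1cc(C)c(O)c(C)c1CO
F4 | step 7 | 5-hydroxy-4,6-dimethyl-2-benzofuran-1(3H)-one | Cc1cc2C(=O)OCc2c(C)c1O
F5 | step 8 | 5-bromo seco-andibenin B methyl ketone (19 with Br on the lactone γ-carbon) | CC1(C)OC(=O)C=CC1(Br)CC[C@@]12C[C@@]3(C)C=C4C(=O)OC[C@]41[C@@](C)(CC2C(C)=O)C3=O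
F6 | step 5 | 3-{[(2R)-6-(6,6-dimethyl-2-oxo-5,6-dihydro-2H-pyran-5-yl)hex-3-yn-2-yl]oxy}-5-hydroxy-4,6-dimethyl-2-benzofuran-1(3H)-one | C[C@@H](OC1OC(=O)c2cc(C)c(O)c(C)c21)C#CCCC1C=CC(=O)OC1(C)C
F7 | step 5 | 3-{[(2R)-6-(6,6-dimethyl-2-oxo-5,6-dihydro-2H-pyran-5-yl)-3,4-dimethylidenehexan-2-yl]oxy}-5-hydroxy-4,6-dimethyl-2-benzofuran-1(3H)-one | C[C@@H](OC1OC(=O)c2cc(C)c(O)c(C)c21)C(=C)C(=C)CCC1C=CC(=O)OC1(C)C
F8 | step 5 | cage lactol (19 with OH on the butenolide CH2 carbon) | CC1(C)OC(=O)C=CC1CC[C@@]12C[C@@]3(C)C=C4C(=O)OC(O)[C@]41[C@@](C)(CC2C(C)=O)C3=O
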